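The numbers in the tables come from a simulation on assumed constants; noise was put on by code.

**Next run.** The ochre flask is to be read at 30 h, and the next charge is either Tuesday's or Thursday's.

| flask | substrate | reagent in the second phase | remark | time | volume of the second phase over the first |
|---|---|---|---|---|---|
| ochre | 0.050 M | 4 equiv | the very flask that is asked about, followed so far |  |  |
| red | 0.034 M | 4 equiv | run made earlier |  |  |
| flask | 0.050 M | 4.00 equiv |  | 30 h | 2.0 |

- ochre (time / h: target / %, substrate / %): 0.333: 0, 100.5; 1.00: 0.5, 99.7; 1.50: 1.1, 98.4; 2.50: 1.3, 97.9; 4.00: 2.6, 97.1; 5.00: 3.6, 96.3; 6.00: 4.5, 94.8
- red (time / h: target / %, substrate / %): 1.50: 0.4, 99.0; 3.00: 1.4, 98.4; 5.00: 3.1, 97.5; 6.00: 2.7, 97.2; 8.00: 4.2, 94.9; 10.0: 5.1, 93.7; 12.0: 6.1, 93.1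

(standard deviation of a reading: 0.3 percentage points)

- in the second phase: reagent in the second phase; everything else is in the first
- charges count per volume of the first phase; a concentration in a rate is the amount of a species over the volume of its own phase; every rate counts per litre of the first phase
- the earlier runs hold the two phases in the same ratio of volumes as the flask asked about

1. amount of target at 30 h, in percent of the substrate charged
2. the change that raises the amount of target at 30 h, in percent of the substrate charged most ("none" if none brings more than 2 percentage points) (Tuesday's / Thursday's / none)
3. amount of target at 30 h, in percent of the substrate charged, after Thursday's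

- Tuesday's: doubling the transfer coefficient of the reagent in the second phase, all else as stated
- Thursday's: doubling the amount of reagent in the second phase, all else as stated

**Frozen constant.** The reckoning here freezes c(reagent in the reaction phase) and treats the loss of substrate as pseudo-first-order. The last ochre reading gives 0.00890 h⁻¹ for the frozen loss constant k′, minus the logarithm of the fraction of substrate left, over the time. The red run reads 0.00596 h⁻¹. Their ratio, 1.49, stands beside the charge ratio, 1.47, but the ochre reading at 5.00 h against the red reading at 10.0 h gives 1.16, so with a scatter of 0.3 percentage points these single readings do not show how k′ moves with the charge.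

**Own reckoning.** Held to 30 h, k′ leaves 76.6% of substrate in the ochre flask. The 23.4% consumed is the ceiling on target, taking one target per substrate; this reckoning gives no closer figure for target. At one reagent per substrate, the draw is 5.86% of the reagent charge, and the freeze is kept.

**The decision.** The two runs moved the reagent in the second phase only together with the substrate, so it is an assumption here that c(reagent in the reaction phase) doubles with that reagent; on this assumption Thursday's doubles k′, and 41.4% of substrate is consumed. Neither run moved the transfer coefficient, so the readings put no number on Tuesday's. Thursday's is the charge to make.

**Forecast.** The forecast gives 21% of target (range 18% to 25%), chooses Thursday's, and gives 37% after it (range 29% to 42%): “Doubling the reagent doubles k′, giving about 37%.”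

**Result.** The ochre flask gives 12.9% of target. Thursday's gains 7.7 points, more than the 2.5 points of Tuesday's, and ends at 20.6%.

    reagent in the reaction phase ⇌ reagent in the second phase, rate k1*([reagent in the reaction phase] - [reagent in the second phase]/K1) per volume of the first phase (partition coefficient = 88.7, kL = 0.860 h⁻¹)
    substrate + reagent in the reaction phase → target (k = 14.4 M⁻¹ h⁻¹)
    reagent in the reaction phase + target → over-reacted product (k = 12.8 M⁻¹ h⁻¹)
    target ⇌ isomer of the product (K = 2.70, k = 0.0389 h⁻¹)

**Same constant.** At 30.0 h, the ochre flask holds 77% of substrate, beside the 76.6% reckoned with k′. Its target, 12.9%, is less than the 23.4% reckoned as consumed, while the isomer of the product stands at 7.90% and the over-reacted product at 1.83%. For the neighbouring flask stopped at 8.0 h, the same k′ leaves 93.1% of substrate. That flask holds 94% of substrate and 5.31% of target.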